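**Plan** (target numbering: O1, C2, C3, C3a, C4–C11, C11a; ring A = γ-lactone, ring B = ten-membered carbocycle)
Retrosynthetic cuts, in order: lactone O1–C11a (allyl-palladium lactonisation of a C9/C10 vinyl carbonate, CO2 extruded); C3–C3a (allyl-palladium alkylation of a ring diene monoepoxide, then methylenation); ring olefin C3a=C11a (metathesis); C9–C10 (Ni/Cr coupling).
Forward: the chain is built from neryl acetate, acrolein and angelic acid; ring B closes by metathesis in step 9; the acrylate arm is added on the ring; ring A closes last.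
Stereochemistry: C7/C8 from a Sharpless epoxidation and C4 from a catalytic vinylzinc addition; C9 by Felkin–Anh addition; a temporary C10–C11 epoxide by hydroxyl-directed epoxidation.
C3a and then C11a are relayed from that epoxide by two allyl-palladium displacements, each with net retention.
Enabling feature: in ring B the lactone oxygen on C11a and the hydroxyl on C9 lie syn-1,4 across the Z C10=C11 olefin, which is what results when a C10–O bond is ionised and oxygen returns at C11a on the same face.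

Key step: step 14

Remark: the angeloyl group is assumed to survive the neutral or weakly basic conditions of steps 4–14 without isomerising to the tiglate.

Step 1
Reactants: 1 neryl acetate
Product: 2 (2Z)-3-methyl-6-oxohex-2-en-1-yl acetate
Conditions: O3 (1 equiv), CH2Cl2/pyridine, –78 °C; then Me2S
Reagents that add atoms: ozone, [O-][O+]=O
Why: Chemoselective ozonolysis, because the 6,7-olefin is more electron-rich than the 2,3-olefin, which is deactivated by the allylic acetoxy group; no stereocenter is formed.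

Step 2
Reactants: 2 (2Z)-3-methyl-6-oxohex-2-en-1-yl acetate
Product: 3 (2Z,6R)-6-hydroxy-3-methylocta-2,7-dien-1-yl acetate
Conditions: Zn(CH=CH2)2 (from CH2=CHMgBr and ZnCl2), (–)-MIB (10 mol%), toluene, –20 °C; aq. NH4Cl
Reagents that add atoms: vinylmagnesium bromide, C=C[Mg]Br
Why: Amino-alcohol-catalysed enantioselective vinylzinc addition to an aldehyde, in which the ligand should direct vinyl to the Si face and so set C4 as R, while the acetate is inert to the organozinc.

Step 3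
Reactants: 3 (2Z,6R)-6-hydroxy-3-methylocta-2,7-dien-1-yl acetate
Product: 4 (3R,6Z)-8-acetoxy-6-methylocta-1,6-dien-3-yl (2Z)-2-methylbut-2-enoate
Conditions: angelic acid, 2,4,6-Cl3C6H2COCl, Et3N, toluene, 25 °C; then 3, 80 °C
Reagents that add atoms: angelic acid, C/C=C(/C)C(=O)O
Why: Yamaguchi mixed-anhydride esterification, run without nucleophilic catalyst so that the angeloyl group should be transferred without Z to E isomerisation and C4 is acylated with retention.

Step 4
Reactants: 4 (3R,6Z)-8-acetoxy-6-methylocta-1,6-dien-3-yl (2Z)-2-methylbut-2-enoate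
Product: 5 (3R,6Z)-8-hydroxy-6-methylocta-1,6-dien-3-yl (2Z)-2-methylbut-2-enoate
Conditions: K2CO3 (0.2 equiv), MeOH, 0 °C
Reagents that add atoms: none
Why: Base-catalysed transesterification, which should cleave the unhindered primary acetate much faster than the hindered, conjugated secondary angelate.

Step 5
Reactants: 5 (3R,6Z)-8-hydroxy-6-methylocta-1,6-dien-3-yl (2Z)-2-methylbut-2-enoate
Product: 6 (3R)-5-[(2S,3R)-3-(hydroxymethyl)-2-methyloxiran-2-yl]pent-1-en-3-yl (2Z)-2-methylbut-2-enoate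
Conditions: Ti(OiPr)4 (10 mol%), D-(–)-diisopropyl tartrate (12 mol%), t-BuOOH, 4 Å MS, CH2Cl2, –20 °C
Reagents that add atoms: tert-butyl hydroperoxide, CC(C)(C)OO
Why: Sharpless asymmetric epoxidation of the (Z)-trisubstituted primary allylic alcohol, where the D-tartrate should give the (2R,3S) epoxide as it does with nerol (C8 and C7 of the target) and leave the vinyl group and the conjugated ester untouched.

Step 6
Reactants: 6 (3R)-5-[(2S,3R)-3-(hydroxymethyl)-2-methyloxiran-2-yl]pent-1-en-3-yl (2Z)-2-methylbut-2-enoate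
Product: 7 (3R)-5-[(2S,3S)-3-formyl-2-methyloxiran-2-yl]pent-1-en-3-yl (2Z)-2-methylbut-2-enoate
Conditions: TEMPO (10 mol%), PhI(OAc)2, CH2Cl2, 25 °C
Reagents that add atoms: none
Why: Oxoammonium (TEMPO) oxidation of the primary alcohol to the epoxy aldehyde under near-neutral conditions, which should neither open the epoxide nor epimerise C8.

Step 7
Reactants: 8 acrolein
Product: 9 (3Z)-4-iodopenta-1,3-diene
Conditions: EtPPh3+ I–, n-BuLi, THF, 25 °C; I2, –78 °C; NaN(SiMe3)2, –20 °C; then 8, –78 °C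
Reagents that add atoms: ethyltriphenylphosphonium iodide, CC[P+](c1ccccc1)(c1ccccc1)c1ccccc1.[I-]; iodine, II
Why: Stork–Zhao-type Wittig olefination with the in situ α-iodo ylide, which under kinetic control should place iodine cis to the vinyl group (Z).

Step 8
Reactants: 7 (3R)-5-[(2S,3S)-3-formyl-2-methyloxiran-2-yl]pent-1-en-3-yl (2Z)-2-methylbut-2-enoate; 9 (3Z)-4-iodopenta-1,3-diene
Product: 10 (3R)-5-{(2S,3R)-3-[(1R,2Z)-1-hydroxy-2-methylpenta-2,4-dien-1-yl]-2-methyloxiran-2-yl}pent-1-en-3-yl (2Z)-2-methylbut-2-enoate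
Conditions: CrCl2 (4 equiv), NiCl2 (2 mol%), DMSO, 25 °C
Reagents that add atoms: none
Why: Nozaki–Hiyama–Kishi coupling, in which the alkenylchromium adds to the aldehyde with retention of olefin geometry and tolerance of both esters, and Felkin–Anh attack anti to the epoxide C–O bond should give the anti epoxy alcohol (C9 R).

Step 9
Reactants: 10 (3R)-5-{(2S,3R)-3-[(1R,2Z)-1-hydroxy-2-methylpenta-2,4-dien-1-yl]-2-methyloxiran-2-yl}pent-1-en-3-yl (2Z)-2-methylbut-2-enoate
Product: 11 (1R,2Z,4Z,6R,7R,8S)-7,8-epoxy-6-hydroxy-5,8-dimethylcyclodeca-2,4-dien-1-yl (2Z)-2-methylbut-2-enoate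
Conditions: second-generation Hoveyda–Grubbs catalyst (10 mol%), toluene (1 mM), 80 °C
Reagents that add atoms: none
Why: Diene–ene ring-closing metathesis between the two monosubstituted vinyl termini, helped by the cis-epoxide and the Z-trisubstituted olefin as turn elements, with the ten-membered ring enforcing the Z geometry of the new C3a=C11a olefin.

Step 10
Reactants: 11 (1R,2Z,4Z,6R,7R,8S)-7,8-epoxy-6-hydroxy-5,8-dimethylcyclodeca-2,4-dien-1-yl (2Z)-2-methylbut-2-enoate
Product: 12 (1R,2Z,4R,5S,6S,7R,8S)-4,5:7,8-diepoxy-6-hydroxy-5,8-dimethylcyclodec-2-en-1-yl (2Z)-2-methylbut-2-enoate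
Conditions: VO(acac)2 (5 mol%), t-BuOOH, CH2Cl2, 0 °C
Reagents that add atoms: tert-butyl hydroperoxide, CC(C)(C)OO
Why: Hydroxyl-directed vanadium epoxidation, which should touch only the allylic C10=C11 olefin and deliver oxygen syn to the C9 hydroxyl, as with medium-ring (Z)-cycloalkenols and reinforced by the geminal methyl group.

Step 11
Reactants: 12 (1R,2Z,4R,5S,6S,7R,8S)-4,5:7,8-diepoxy-6-hydroxy-5,8-dimethylcyclodec-2-en-1-yl (2Z)-2-methylbut-2-enoate
Product: 13 (1R,2R,3Z,5R,6S,7R,8S)-2-(2,2-dimethyl-4,6-dioxo-1,3-dioxan-5-yl)-7,8-epoxy-5,6-dihydroxy-5,8-dimethylcyclodec-3-en-1-yl (2Z)-2-methylbut-2-enoate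
Conditions: Pd2(dba)3·CHCl3 (2.5 mol%), PPh3 (10 mol%), Meldrum's acid (3 equiv), THF, 0 to 25 °C
Reagents that add atoms: Meldrum's acid, CC1(C)OC(=O)CC(=O)O1
Why: Tsuji–Trost alkylation of a cyclic diene monoepoxide under neutral conditions, where zerovalent palladium opens the allylic C11–O bond anti and the carbon acid attacks the distal terminus C3a anti to the metal, so the new C–C bond should form cis-1,4 to the freed C10 hydroxyl (C3a R).

Step 12
Reactants: 13 (1R,2R,3Z,5R,6S,7R,8S)-2-(2,2-dimethyl-4,6-dioxo-1,3-dioxan-5-yl)-7,8-epoxy-5,6-dihydroxy-5,8-dimethylcyclodec-3-en-1-yl (2Z)-2-methylbut-2-enoate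
Product: 14 (1R,2R,3Z,5R,6S,7R,8S)-7,8-epoxy-5,6-dihydroxy-5,8-dimethyl-2-{3-oxo-3-[2-(trimethylsilyl)ethoxy]prop-1-en-2-yl}cyclodec-3-en-1-yl (2Z)-2-methylbut-2-enoate
Conditions: Me2N+=CH2 I– (2.5 equiv), Me3SiCH2CH2OH/MeCN, 65 °C
Reagents that add atoms: dimethylmethylideneammonium iodide (Eschenmoser's salt), C=[N+](C)C.[I-]; 2-(trimethylsilyl)ethanol, C[Si](C)(C)CCO
Why: One-pot alcoholysis of the Meldrum's acid ring, Mannich reaction and decarboxylative elimination, the known α-methylenation of monosubstituted Meldrum's acids, which should give the acrylate without touching a stereocenter.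

Step 13
Reactants: 14 (1R,2R,3Z,5R,6S,7R,8S)-7,8-epoxy-5,6-dihydroxy-5,8-dimethyl-2-{3-oxo-3-[2-(trimethylsilyl)ethoxy]prop-1-en-2-yl}cyclodec-3-en-1-yl (2Z)-2-methylbut-2-enoate
Product: 15 (1R,2R,3Z,5R,6S,7R,8S)-5,6-(carbonyldioxy)-7,8-epoxy-5,8-dimethyl-2-{3-oxo-3-[2-(trimethylsilyl)ethoxy]prop-1-en-2-yl}cyclodec-3-en-1-yl (2Z)-2-methylbut-2-enoate
Conditions: CDI (1.5 equiv), DBU (cat.), CH2Cl2, 25 °C
Reagents that add atoms: 1,1'-carbonyldiimidazole, O=C(n1ccnc1)n1ccnc1
Why: Cyclic carbonate formation from the cis-1,2-diol with both C–O bonds retained, which turns the tertiary allylic C10 oxygen into a leaving group while masking the C9 hydroxyl.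

Step 14
Reactants: 15 (1R,2R,3Z,5R,6S,7R,8S)-5,6-(carbonyldioxy)-7,8-epoxy-5,8-dimethyl-2-{3-oxo-3-[2-(trimethylsilyl)ethoxy]prop-1-en-2-yl}cyclodec-3-en-1-yl (2Z)-2-methylbut-2-enoate
Product: 17 (3aR,4R,7S,8R,9R,10Z,11aS)-7,8-epoxy-9-hydroxy-7,10-dimethyl-3-methylidene-2-oxo-2,3,3a,4,5,6,7,8,9,11a-decahydrocyclodeca[b]furan-4-yl (2Z)-2-methylbut-2-enoate, via carboxylic acid 16 (not isolated)
Conditions: Bu4NF (1.1 equiv), THF, 0 °C; then Pd(PPh3)4 (5 mol%), 0 to 25 °C; aq. NH4Cl
Reagents that add atoms: none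
Why: Fluoride removes the 2-(trimethylsilyl)ethyl group as ethene and Me3SiF to give carboxylate 16; zerovalent palladium then ionises the tertiary allylic C10–O bond of the carbonate from the face opposite to oxygen, CO2 is lost, and an anti,anti-η3-allyl over C10–C11–C11a forms with the C9 oxygen set free. The closest known reaction type is the decarboxylative allylic substitution of vinyl ethylene carbonates, equivalent to the syn-1,4-addition of carboxylic acids to cyclic 1,3-diene monoepoxides (Tsuji–Trost manifold). Ring A closes by 5-exo attack of the tethered carboxylate oxygen on the allyl terminus C11a, anti to palladium. Because ionisation and attack are both anti to the metal, oxygen returns on the face it left, so C11a (S) is dictated by the C10 carbonate configuration and should emerge cis to the C3a substituent and syn-1,4 to the untouched C9 hydroxyl, while the anti,anti allyl held in ring B gives the Z C10=C11 olefin. The step needs attack at C11a and not at C10, and ionisation of this carbonate only; five- versus seven-membered ring closure secures the first, and the second follows because the C4 angelate is homoallylic and the C7–C8 epoxide is not allylic.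

**Compound list**
1 | neryl acetate, (2Z)-3,7-dimethylocta-2,6-dien-1-yl acetate | CC(C)=CCC/C(C)=C\COC(C)=O | starting material
2 | (2Z)-3-methyl-6-oxohex-2-en-1-yl acetate | O=CCC/C(C)=C\COC(C)=O | intermediate
3 | (2Z,6R)-6-hydroxy-3-methylocta-2,7-dien-1-yl acetate | C=C[C@H](O)CC/C(C)=C\COC(C)=O | intermediate
4 | (3R,6Z)-8-acetoxy-6-methylocta-1,6-dien-3-yl (2Z)-2-methylbut-2-enoate | C=C[C@H](OC(=O)/C(C)=C\C)CC/C(C)=C\COC(C)=O | intermediate
5 | (3R,6Z)-8-hydroxy-6-methylocta-1,6-dien-3-yl (2Z)-2-methylbut-2-enoate | C=C[C@H](OC(=O)/C(C)=C\C)CC/C(C)=C\CO | intermediate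
6 | (3R)-5-[(2S,3R)-3-(hydroxymethyl)-2-methyloxiran-2-yl]pent-1-en-3-yl (2Z)-2-methylbut-2-enoate | OC[C@H]1O[C@@]1(C)CC[C@@H](OC(=O)/C(C)=C\C)C=C | intermediate
7 | (3R)-5-[(2S,3S)-3-formyl-2-methyloxiran-2-yl]pent-1-en-3-yl (2Z)-2-methylbut-2-enoate | O=C[C@H]1O[C@@]1(C)CC[C@@H](OC(=O)/C(C)=C\C)C=C | intermediate
8 | acrolein (prop-2-enal) | C=CC=O | starting material
9 | (3Z)-4-iodopenta-1,3-diene | C=C/C=C(/C)I | intermediate
10 | (3R)-5-{(2S,3R)-3-[(1R,2Z)-1-hydroxy-2-methylpenta-2,4-dien-1-yl]-2-methyloxiran-2-yl}pent-1-en-3-yl (2Z)-2-methylbut-2-enoate | C=C/C=C(/C)[C@@H](O)[C@H]1O[C@@]1(C)CC[C@@H](OC(=O)/C(C)=C\C)C=C | intermediate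
11 | (1R,2Z,4Z,6R,7R,8S)-7,8-epoxy-6-hydroxy-5,8-dimethylcyclodeca-2,4-dien-1-yl (2Z)-2-methylbut-2-enoate | C/C=C(/C)C(=O)O[C@H]1/C=C\C=C(\C)[C@@H](O)[C@H]2O[C@@]2(C)CC1 | intermediate
12 | (1R,2Z,4R,5S,6S,7R,8S)-4,5:7,8-diepoxy-6-hydroxy-5,8-dimethylcyclodec-2-en-1-yl (2Z)-2-methylbut-2-enoate | C/C=C(/C)C(=O)O[C@H]1/C=C\[C@H]2O[C@@]2(C)[C@@H](O)[C@H]3O[C@@]3(C)CC1 | intermediate
13 | (1R,2R,3Z,5R,6S,7R,8S)-2-(2,2-dimethyl-4,6-dioxo-1,3-dioxan-5-yl)-7,8-epoxy-5,6-dihydroxy-5,8-dimethylcyclodec-3-en-1-yl (2Z)-2-methylbut-2-enoate | C/C=C(/C)C(=O)O[C@H]1[C@@H](C3C(=O)OC(C)(C)OC3=O)/C=C\[C@@](C)(O)[C@@H](O)[C@H]2O[C@@]2(C)CC1 | intermediate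
14 | (1R,2R,3Z,5R,6S,7R,8S)-7,8-epoxy-5,6-dihydroxy-5,8-dimethyl-2-{3-oxo-3-[2-(trimethylsilyl)ethoxy]prop-1-en-2-yl}cyclodec-3-en-1-yl (2Z)-2-methylbut-2-enoate | C/C=C(/C)C(=O)O[C@H]1[C@@H](C(=C)C(=O)OCC[Si](C)(C)C)/C=C\[C@@](C)(O)[C@@H](O)[C@H]2O[C@@]2(C)CC1 | intermediate
15 | (1R,2R,3Z,5R,6S,7R,8S)-5,6-(carbonyldioxy)-7,8-epoxy-5,8-dimethyl-2-{3-oxo-3-[2-(trimethylsilyl)ethoxy]prop-1-en-2-yl}cyclodec-3-en-1-yl (2Z)-2-methylbut-2-enoate | C/C=C(/C)C(=O)O[C@H]1[C@@H](C(=C)C(=O)OCC[Si](C)(C)C)/C=C\[C@@]3(C)OC(=O)O[C@H]3[C@H]2O[C@@]2(C)CC1 | intermediate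
16 | (1R,2R,3Z,5R,6S,7R,8S)-2-(1-carboxyethenyl)-5,6-(carbonyldioxy)-7,8-epoxy-5,8-dimethylcyclodec-3-en-1-yl (2Z)-2-methylbut-2-enoate | C/C=C(/C)C(=O)O[C@H]1[C@@H](C(=C)C(=O)O)/C=C\[C@@]3(C)OC(=O)O[C@H]3[C@H]2O[C@@]2(C)CC1 | intermediate
17 | (3aR,4R,7S,8R,9R,10Z,11aS)-7,8-epoxy-9-hydroxy-7,10-dimethyl-3-methylidene-2-oxo-2,3,3a,4,5,6,7,8,9,11a-decahydrocyclodeca[b]furan-4-yl (2Z)-2-methylbut-2-enoate | C=C1C(=O)O[C@H]2/C=C(/C)[C@@H](O)[C@H]3O[C@@]3(C)CC[C@@H](OC(=O)/C(C)=C\C)[C@@H]12 | target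

Total step count: 14. Longest linear sequence: 13 steps (steps 1–6 and 8–14).

**Steps most likely to fail**

Step 9. Ring closure may lose to oligomerisation, or the ruthenium carbene may engage the internal diene olefin, because of the strain of the ten-membered diene. The fallback closes ring B at the C9–C10 bond and sets out from 7. Z-selective cross-metathesis of its vinyl group with the terminal olefin of 9, using the cyclometalated alkylidene [1-(adamantan-2-id-1-yl)-3-mesitylimidazolidin-2-ylidene](nitrato)(2-isopropoxybenzylidene)ruthenium, would give (3R,4Z,6Z)-1-[(2S,3S)-3-formyl-2-methyloxiran-2-yl]-7-iodoocta-4,6-dien-3-yl (2Z)-2-methylbut-2-enoate F1. An intramolecular CrCl2/NiCl2 coupling of F1 at high dilution in DMSO would then return to 11, replacing steps 8 and 9.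

Step 10. Facial selectivity of the directed epoxidation may be poor in this ring, and the allylic alcohol may be over-oxidised to the enone. The fallback sets out from 10 and epoxidises before ring closure under reagent control. Ti(OiPr)4, t-BuOOH and the diisopropyl tartrate enantiomer matched to the (R)-carbinol should give the erythro vinyl epoxide (3R)-5-{(2S,3R)-3-[(S)-[(2S,3R)-3-ethenyl-2-methyloxiran-2-yl](hydroxy)methyl]-2-methyloxiran-2-yl}pent-1-en-3-yl (2Z)-2-methylbut-2-enoate F2. Ring-closing metathesis of F2 with the second-generation Hoveyda–Grubbs catalyst would then join the route at 12.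

Step 8. Facial discrimination in the addition to the epoxy aldehyde may be low, and divalent chromium may reductively open the epoxide. The fallback sets out from 10 obtained as an epimer mixture at C9. Oxidation with Dess–Martin periodinane would give the dienone (3R)-5-{(2S,3S)-2-methyl-3-[(2Z)-2-methylpenta-2,4-dienoyl]oxiran-2-yl}pent-1-en-3-yl (2Z)-2-methylbut-2-enoate F3. Chelation-controlled reduction of F3 with Zn(BH4)2 in ether at –20 °C would return the single anti epoxy alcohol 10.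

Further compounds
F1 | step 9 | (3R,4Z,6Z)-1-[(2S,3S)-3-formyl-2-methyloxiran-2-yl]-7-iodoocta-4,6-dien-3-yl (2Z)-2-methylbut-2-enoate | O=C[C@H]1O[C@@]1(C)CC[C@@H](OC(=O)/C(C)=C\C)/C=C\C=C(\C)I
F2 | step 10 | (3R)-5-{(2S,3R)-3-[(S)-[(2S,3R)-3-ethenyl-2-methyloxiran-2-yl](hydroxy)methyl]-2-methyloxiran-2-yl}pent-1-en-3-yl (2Z)-2-methylbut-2-enoate | C=C[C@H]1O[C@@]1(C)[C@@H](O)[C@H]2O[C@@]2(C)CC[C@@H](OC(=O)/C(C)=C\C)C=C
F3 | step 8 | (3R)-5-{(2S,3S)-2-methyl-3-[(2Z)-2-methylpenta-2,4-dienoyl]oxiran-2-yl}pent-1-en-3-yl (2Z)-2-methylbut-2-enoate | C=C/C=C(/C)C(=O)[C@H]1O[C@@]1(C)CC[C@@H](OC(=O)/C(C)=C\C)C=C
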